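The numbers in the tables stem from a simulated flask on assumed constants, and the scatter is random.

In a one-step world from intermediate A to product, each point of A lost is a point of product gained, and time drops out when I divide the one rate by the other. I test that world on the earlier runs.

| flask | starting material | gas | remark | time |
|---|---|---|---|---|
| green | 5 mM | 4 mM (held) | run made earlier |  |
| grey | 7.5 mM | 4 mM (held) | run made earlier |  |
| flask | 10 mM | 4.0 mM (held) |  | 10 min |

- green (time / min: product / %, intermediate A / %): 0.667: 22, 8; 2.00: 47, 12; 4.00: 65, 11; 6.00: 74, 8; 8.00: 79, 3
- grey (time / min: product / %, intermediate A / %): 0.667: 24, 6; 1.33: 38, 9; 2.50: 53, 11; 4.00: 66, 15; 8.00: 76, 8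

(standard deviation of a reading: 2 percentage points)

- at the start none of partner is dissolved
- reactions considered so far: starting material <-> intermediate A; intermediate A <-> intermediate B; starting material <-> product; starting material <-> intermediate B; gas <-> partner; intermediate B -> decomposed reagent

* amount of product in the flask at 10 min, in percent of the starting material charged
* amount of intermediate A in the flask at 10 min, in percent of the starting material charged
* amount of decomposed reagent in the flask at 10 min, in percent of the starting material charged
* amount of starting material in the flask at 10 min, in percent of the starting material charged

Does the charge matter? At 4.00 min the grey run holds 1.02 times the percentage of product in the green run, with 1.50 times the charge. So I carry the percentages over to the 10 mM flask as first-order behaviour.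

What does a point of A buy? From 4.00 min to 8.00 min the two runs together gain 24 percentage points of product and lose 15 points of intermediate A. The exchange ratio, product gained per point of intermediate A lost, is therefore 1.60, a rough reading given the scatter. Product gains more than A gives up, so another species feeds it too.

How far does this reach? At the same pace, A loses 3.8 points more by 10 min. From the two-run means at 8.00 min, 77.5 % product and 5.50 % A, I reckon 83.5 % product and 1.75 % A.

The forecast gives 79 % product, 7 % A, 10 % decomposed reagent and 3 % starting material, holding that A “lingers more at higher loading”. On A we part.

The flask gives 81.8 % product, 7.49 % decomposed reagent and 5.57 % starting material. Intermediate A stands at 4.18 %, so the forecast holds, and this amount of intermediate A lies between its number and mine.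

    starting material ⇌ intermediate A (K = 0.460, k = 0.00200 s⁻¹)
    intermediate A ⇌ intermediate B (K = 0.380, k = 0.00200 s⁻¹)
    starting material ⇌ product (K = 25.0, k = 0.00760 s⁻¹)
    starting material ⇌ intermediate B (k = 0.00930 s⁻¹)
    gas ⇌ partner, rate k5*(csat - [partner]) (kL = 0.0130 s⁻¹)
    intermediate B → decomposed reagent (k = 0.00380 s⁻¹)

From 5.00 min to 10 min this flask's exchange ratio is 2.16. Carrying 1.60 from its state at 5.00 min to the neighbour read at 6.0 min gives 73.0 % product, and that neighbour holds 74.3 %. The neighbour read at 6.0 min holds more starting material, 9.66 %, than the 3 % forecast for 10 min, so a reading at that level at 10 min would make the forecast wrong. The step from starting material to intermediate B has done half its turnover by 0.102 min, and at 1.00 min intermediate B stands at 8.62 % beside 49.6 % starting material. Starting material falls to 11.9 % at 5.00 min, and at 100 min product stands at 77.2 % with 18.2 % decomposed reagent.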